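With a small charge, [Ek] = 27 mM, you have to decide whether the next run should stand longer or hold more Ek. The ochre run is this same flask followed so far, so its readings speak for the first choice.

the same everywhere: Ek 27 mM

|  | remark | time |
|---|---|---|
| ochre | the very flask that is asked about, followed so far |  |
| flask |  | 6.0 d |

ochre run (percent of the Ek charged)

| time / d | Ek / % | Dz / % | Zo / % |
|---|---|---|---|
| 0.250 | 21.0 | 1.7 | 15.0 |
| 0.417 | 8.2 | 2.8 | 27.8 |
| 0.625 | 1.6 | 6.2 | 37.6 |
| 1.04 | 1.3 | 7.5 | 51.2 |
| 1.67 | 0 | 8.2 | 60.5 |
| 3.00 | 0 | 6.9 | 58.7 |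

(scatter of a reading: 1 percentage point)

- in percentages every species weighs as the Ek in it: one Ux counts as two
- reactions considered so far: Ek -> Zu; Zu -> Lx; Ek -> Eb; Eb -> Zo; Eb -> Jo; Jo -> Dz; 2 Ek -> Ux; Dz <-> Uv
- the reaction counts as stopped when no species that holds the Ek changes by six tenths of a point or more over the second half of the time

1. at 6.0 d, what has stopped the reaction, if anything has (forward and back rates have come level / all of Ek has reacted / it is still moving)
2. part of the Ek gone at 6.0 d
3. the Dz standing at 6.0 d, as a percentage of the Ek charged
4. the Zo standing at 6.0 d, as a percentage of the Ek charged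

Ek reads 0 % by 1.67 d, and Zo and Dz read 60.5 % and 8.2 % there, then 58.7 % and 6.9 % at 3.00 d, so these readings show no gain from standing longer. My own reckoning keeps Ek at 0 % and takes the mean of those pairs: Zo 59.6 %, Dz 7.55 %.

For the second choice I carry the split, the Zo standing per Dz standing over those last readings: 7.89. It is a ratio of what stands, not a selectivity factor between the branches, since the scheme lets Dz pass on into Uv. With a scatter of 1 percentage point on such small Dz readings, it is a loose reading. In the scheme, Zo and Dz both descend from Eb, and each step between takes one molecule, so I expect the charge to leave the split alone and to act upstream, where two Ek join into Ux. The next run should therefore change the charge, not the time, with one late reading of Zo and Dz to test the split.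

The forecast gives all of Ek has reacted, 100 % gone, Dz 7.3 % and Zo 60 %, setting Dz below mine, on grounds such as “Zo has no onward step in the scheme”.

The flask gives all of Ek has reacted, 100 % gone, Dz 8.06 % and Zo 59.5 %.

    Ek → Zu (k = 0.0190 h⁻¹)
    Zu → Lx (k = 0.0360 h⁻¹)
    Ek → Eb (k = 0.190 h⁻¹)
    Eb → Zo (k = 0.0860 h⁻¹)
    Eb → Jo (k = 0.0190 h⁻¹)
    Jo → Dz (k = 0.180 h⁻¹)
    2 Ek → Ux (k = 2.10 M⁻¹ h⁻¹)
    Dz ⇌ Uv (K = 0.630, k = 0.200 h⁻¹)

The forecast holds for this flask, while the neighbour with 68 mM of Ek, read at the same 6.0 d, holds Zo 46.9 % and Dz 6.36 %, both under the forecast , with Ux 37.0 % against 20.1 % in this flask. Yet the split comes to 7.38 in this flask and 7.37 in the neighbour, and the neighbour's Zo divided by the read 7.89 gives Dz 5.94 %. The path from Eb to Zo is a part of the reason why Dz stands so low in this flask: with that path taken away, Dz stands at 41.1 % instead of 8.06 %.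

Readings and results stem from a simulated flask on assumed constants; scatter was added.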